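**Plan**

1. Numbering: hexan-2-yl chain of the target, C1 = CH3, C2 = C–O-myristoyl, C3 and C4 = diol carbons, C5 = CH2, C6 = carbinol on C4 of the 2,4-disubstituted oxazole.
2. Retrosynthetic cuts, in order: the C3–O benzyl ether; the C5–C6 bond together with the C4–H bond (aldol plus carbonyl reduction); the C2–O acyl bond; the C4–C5 bond (methyl onto a Weinreb amide); the C2–C3 bond (glycolate aldol with acetaldehyde); the CH2–C5′ bond between the two oxazole rings.
3. Enabling feature: the C5 methylene lies between the C4 and C6 carbinols (a 1,3-syn diol) and C6 sits on oxazole C4. The chain therefore opens into an unenolisable oxazole-4-carbaldehyde and a methyl ketone that enolises only at CH3, so the whole C1–C5 part, myristate included, enters as one piece.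
4. Forward order: bis-oxazole aldehyde 5 in two steps; ketone 16 in five steps (auxiliary loading, glycolate aldol, Weinreb amide, methyl ketone, myristoylation); fragment union with in situ reduction; debenzylation.
5. Stereochemistry: C2 and C3 come from an Evans syn-glycolate aldol with (R)-4-benzyloxazolidinone, which also delivers the two oxygens differentiated (C3–OBn, C2–OH). C6 comes from the isopinocampheyl ligands on boron in the aldol, and C4 from C6 by hydride addition to the boron aldolate chelate (4,6-syn).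

Key step: step 8

Remark (assumption): (−)-Ipc2BCl, from (+)-α-pinene, is taken as the antipode that directs a methyl-ketone enol borinate to the Re face of an aldehyde. If a trial with 5 shows the opposite sense, (+)-Ipc2BCl replaces it and nothing else changes.
Remark (assumption): compounds 1 and 2 are taken as purchasable building blocks.

**Step 1**
Reactants: 1 methyl 2-(chloromethyl)-1,3-oxazole-4-carboxylate; 2 2-(triisopropylsilyl)-1,3-oxazole-5-boronic acid pinacol ester
Product: 4 methyl 2-(1,3-oxazol-5-ylmethyl)-1,3-oxazole-4-carboxylate, via 2-silyl coupling product 3 (not isolated)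
Conditions: Pd(dppf)Cl2 (5 mol %), K3PO4, dioxane/H2O, 70 °C; then 1 M HCl, THF, rt
Reagents that add atoms: none
Why: Suzuki–Miyaura cross-coupling of an activated heterobenzylic chloride with a heteroaryl boronate (oxidative addition into C–Cl, transmetalation from oxazole C5, reductive elimination), in which the C2 silyl group blocks the most acidic oxazole position and stabilises the boronate and is then removed by acid protodesilylation; no stereocentre is involved.

**Step 2**
Reactants: 4 methyl 2-(1,3-oxazol-5-ylmethyl)-1,3-oxazole-4-carboxylate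
Product: 5 2-(1,3-oxazol-5-ylmethyl)-1,3-oxazole-4-carbaldehyde
Conditions: DIBAL-H (1.2 equiv), CH2Cl2, −78 °C; MeOH, aq. Rochelle salt
Reagents that add atoms: none
Why: Partial ester reduction with DIBAL-H, in which the aluminium hemiacetal of an oxazole-4-carboxylate is stable at −78 °C and collapses to the aldehyde only on work-up, a standard entry to oxazole-4-carbaldehydes.

**Step 3**
Reactants: 6 (R)-4-benzyl-1,3-oxazolidin-2-one; 7 benzyloxyacetyl chloride
Product: 8 (R)-4-benzyl-3-[2-(benzyloxy)acetyl]-1,3-oxazolidin-2-one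
Conditions: n-BuLi, THF, −78 °C; then 7, −78 → 0 °C
Reagents that add atoms: none
Why: N-Acylation of the lithiated oxazolidinone with an acid chloride (loading of the Evans auxiliary), which forms no stereocentre and leaves C4 of the auxiliary untouched.

**Step 4**
Reactants: 8 (R)-4-benzyl-3-[2-(benzyloxy)acetyl]-1,3-oxazolidin-2-one; 9 acetaldehyde
Product: 12 (R)-4-benzyl-3-[(2R,3S)-2-(benzyloxy)-3-hydroxybutanoyl]-1,3-oxazolidin-2-one, via Z-dibutylboron enolate 10 (not isolated), via dibutylboron aldolate 11 (not isolated)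
Conditions: Bu2BOTf, Et3N, CH2Cl2, −78 → 0 °C; 9, −78 → 0 °C; then pH 7 buffer, MeOH, 30% H2O2, 0 °C
Reagents that add atoms: none
Why: Evans syn-aldol reaction, in which the Z-boron enolate reacts through a chair Zimmerman–Traxler transition state on the face opposite the benzyl group of the (R)-auxiliary, setting the 2R,3S (syn) pair that becomes C3 and C2 of the target and leaving the two oxygens differentiated as benzyl ether and free alcohol.

**Step 5**
Reactants: 12 (R)-4-benzyl-3-[(2R,3S)-2-(benzyloxy)-3-hydroxybutanoyl]-1,3-oxazolidin-2-one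
Product: 13 (2R,3S)-2-(benzyloxy)-3-hydroxy-N-methoxy-N-methylbutanamide
Conditions: MeNHOMe·HCl, AlMe3, THF, −20 → 0 °C; aq. Rochelle salt
Reagents that add atoms: N,O-dimethylhydroxylamine hydrochloride, CNOC.Cl
Why: Aluminium amide transamination of an N-acyl oxazolidinone to the Weinreb amide, assisted by the free β-hydroxyl group as its aluminium alkoxide, which does not touch the stereocentres and returns the auxiliary.

**Step 6**
Reactants: 13 (2R,3S)-2-(benzyloxy)-3-hydroxy-N-methoxy-N-methylbutanamide
Product: 14 (3R,4S)-3-(benzyloxy)-4-hydroxypentan-2-one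
Conditions: MeMgBr (3 equiv), THF, −20 → 0 °C; sat. NH4Cl, 0 °C
Reagents that add atoms: methylmagnesium bromide, C[Mg]Br
Why: Grignard addition to a Weinreb amide, in which the first equivalent only deprotonates the hydroxyl group, the chelated tetrahedral intermediate prevents over-addition, and the cold buffered quench is meant to avoid epimerisation at the benzyloxy carbon and retro-aldol cleavage.

**Step 7**
Reactants: 14 (3R,4S)-3-(benzyloxy)-4-hydroxypentan-2-one; 15 tetradecanoyl chloride
Product: 16 (2S,3R)-3-(benzyloxy)-4-oxopentan-2-yl tetradecanoate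
Conditions: pyridine, DMAP (cat.), CH2Cl2, 0 °C
Reagents that add atoms: none
Why: Esterification of the only free hydroxyl group with an acid chloride under weak-base catalysis at 0 °C, which places the myristate on the C2 oxygen before the fragments are joined and should avoid β-elimination of the new acyloxy group.

**Step 8**
Reactants: 16 (2S,3R)-3-(benzyloxy)-4-oxopentan-2-yl tetradecanoate; 5 2-(1,3-oxazol-5-ylmethyl)-1,3-oxazole-4-carbaldehyde
Product: 19 (2S,3S,4S,6R)-3-(benzyloxy)-4,6-dihydroxy-6-[2-(1,3-oxazol-5-ylmethyl)-1,3-oxazol-4-yl]hexan-2-yl tetradecanoate, via diisopinocampheylboron enolate 17 (not isolated), via diisopinocampheylboron aldolate 18 (not isolated)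
Conditions: (−)-Ipc2BCl, Et3N, Et2O, −78 → 0 °C; 5 (CH2Cl2), −78 → −20 °C; LiBH4 (THF), −78 °C; then MeOH, pH 7 buffer, 30% H2O2, 0 °C
Reagents that add atoms: none
Why: Ipc2BCl/Et3N enolises 16 kinetically at the C5 methyl group, enol borinate 17 adds to the unenolisable aldehyde 5 through a cyclic boron-bridged (boat-like) transition state to give aldolate 18, and LiBH4 then delivers hydride to the C4 carbonyl, which is held and activated in the six-membered boron chelate with the C6 oxygen, before buffered peroxide frees the diol. The closest known reaction type is the one-pot boron aldol/in situ borohydride reduction of methyl ketones to 1,3-syn diols, run here with a chiral diisopinocampheylboron enolate. No ring of the product is closed; the only rings are the transient boron chelates. C6 (R) is set by the isopinocampheyl ligands on boron, which direct the enolate to the Re face of the aldehyde (reagent control, chosen because the 1,4/1,5 bias of the C3 and C2 oxygens is not known). C4 (S) is set by C6 through the chelate: hydride attacks axially on the half-chair in which the oxazolyl group is pseudo-equatorial, which gives the 4,6-syn diol and with it the 3,4-anti relationship. The step needs enolisation at CH3 and not at C3–H (which would eliminate myristate), an aldehyde that cannot enolise, and ketone-over-ester reduction; these are secured by the tertiary, benzyloxy-shielded C3–H, by the heteroaryl aldehyde, and by boron activation of the ketone only with LiBH4 kept at −78 °C.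

**Step 9**
Reactants: 19 (2S,3S,4S,6R)-3-(benzyloxy)-4,6-dihydroxy-6-[2-(1,3-oxazol-5-ylmethyl)-1,3-oxazol-4-yl]hexan-2-yl tetradecanoate
Product: 20 (2S,3S,4S,6R)-3,4,6-trihydroxy-6-[2-(1,3-oxazol-5-ylmethyl)-1,3-oxazol-4-yl]hexan-2-yl tetradecanoate
Conditions: H2 (1 atm), 10% Pd/C, EtOAc, rt
Reagents that add atoms: none
Why: Hydrogenolysis of the benzyl ether over palladium under neutral conditions, chosen so that the C2 myristate has no acid or base to carry it to the freed C3 hydroxyl group, while the oxazoles and the ester are expected to survive.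

**Compound list**

1 | methyl 2-(chloromethyl)-1,3-oxazole-4-carboxylate | COC(=O)c1coc(CCl)n1 | starting material
2 | 2-(triisopropylsilyl)-1,3-oxazole-5-boronic acid pinacol ester | CC(C)[Si](C(C)C)(C(C)C)c1ncc(o1)B1OC(C)(C)C(C)(C)O1 | starting material
3 | methyl 2-{[2-(triisopropylsilyl)-1,3-oxazol-5-yl]methyl}-1,3-oxazole-4-carboxylate | COC(=O)c1coc(Cc2cnc(o2)[Si](C(C)C)(C(C)C)C(C)C)n1 | intermediate
4 | methyl 2-(1,3-oxazol-5-ylmethyl)-1,3-oxazole-4-carboxylate | COC(=O)c1coc(Cc2cnco2)n1 | intermediate
5 | 2-(1,3-oxazol-5-ylmethyl)-1,3-oxazole-4-carbaldehyde | O=Cc1coc(Cc2cnco2)n1 | intermediate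
6 | (R)-4-benzyl-1,3-oxazolidin-2-one | O=C1N[C@H](Cc2ccccc2)CO1 | starting material
7 | benzyloxyacetyl chloride | O=C(Cl)COCc1ccccc1 | starting material
8 | (R)-4-benzyl-3-[2-(benzyloxy)acetyl]-1,3-oxazolidin-2-one | O=C(COCc1ccccc1)N1[C@H](Cc2ccccc2)COC1=O | intermediate
9 | acetaldehyde | CC=O | starting material
10 | Z-dibutylboron enolate of 8 | CCCCB(CCCC)O/C(=C\OCc1ccccc1)N1[C@H](Cc2ccccc2)COC1=O | intermediate
11 | dibutylboron aldolate of 12 (O-boryl at the 3-oxygen of the butanoyl chain) | C[C@H](OB(CCCC)CCCC)[C@@H](OCc1ccccc1)C(=O)N1[C@H](Cc2ccccc2)COC1=O | intermediate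
12 | (R)-4-benzyl-3-[(2R,3S)-2-(benzyloxy)-3-hydroxybutanoyl]-1,3-oxazolidin-2-one | C[C@H](O)[C@@H](OCc1ccccc1)C(=O)N1[C@H](Cc2ccccc2)COC1=O | intermediate
13 | (2R,3S)-2-(benzyloxy)-3-hydroxy-N-methoxy-N-methylbutanamide | C[C@H](O)[C@@H](OCc1ccccc1)C(=O)N(C)OC | intermediate
14 | (3R,4S)-3-(benzyloxy)-4-hydroxypentan-2-one | C[C@H](O)[C@@H](OCc1ccccc1)C(C)=O | intermediate
15 | tetradecanoyl (myristoyl) chloride | CCCCCCCCCCCCCC(=O)Cl | starting material
16 | (2S,3R)-3-(benzyloxy)-4-oxopentan-2-yl tetradecanoate | CCCCCCCCCCCCCC(=O)O[C@@H](C)[C@@H](OCc1ccccc1)C(C)=O | intermediate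
17 | diisopinocampheylboron enolate of 16 (O-boryl enol ether at C4, terminal CH2=) | CCCCCCCCCCCCCC(=O)O[C@@H](C)[C@@H](OCc1ccccc1)C(=C)OB([C@@H]1C[C@@H]2C[C@H]([C@H]1C)C2(C)C)[C@@H]1C[C@@H]2C[C@H]([C@H]1C)C2(C)C | intermediate
18 | diisopinocampheylboron aldolate: (2S,3R,6R)-3-(benzyloxy)-6-(diisopinocampheylboryloxy)-6-[2-(1,3-oxazol-5-ylmethyl)-1,3-oxazol-4-yl]-4-oxohexan-2-yl tetradecanoate | CCCCCCCCCCCCCC(=O)O[C@@H](C)[C@@H](OCc1ccccc1)C(=O)C[C@@H](OB([C@@H]1C[C@@H]2C[C@H]([C@H]1C)C2(C)C)[C@@H]1C[C@@H]2C[C@H]([C@H]1C)C2(C)C)c1coc(Cc2cnco2)n1 | intermediate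
19 | (2S,3S,4S,6R)-3-(benzyloxy)-4,6-dihydroxy-6-[2-(1,3-oxazol-5-ylmethyl)-1,3-oxazol-4-yl]hexan-2-yl tetradecanoate | CCCCCCCCCCCCCC(=O)O[C@@H](C)[C@@H](OCc1ccccc1)[C@@H](O)C[C@@H](O)c1coc(Cc2cnco2)n1 | intermediate
20 | (2S,3S,4S,6R)-3,4,6-trihydroxy-6-[2-(1,3-oxazol-5-ylmethyl)-1,3-oxazol-4-yl]hexan-2-yl tetradecanoate | CCCCCCCCCCCCCC(=O)O[C@@H](C)[C@@H](O)[C@@H](O)C[C@@H](O)c1coc(Cc2cnco2)n1 | target

**Step count and risks**

Total step count: 9. Longest linear sequence: 7 steps (steps 3 to 9, from 6 to 20).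

Steps most likely to fail:

1. Step 8. The two faces of the aldehyde may be poorly discriminated if the substrate's own bias opposes the boron ligands. Enolisation towards C3 would lose the myristate by β-elimination, and the acyl group could migrate or be reduced during the hydride and peroxide stages. Fallback (sets out from 13 and 5, returns at 19): the face choice at the aldehyde is avoided by setting C4 first in a 1,3-dipolar cycloaddition and C6 afterwards by chelate-controlled reduction. 13 is acylated with 15 (pyridine, DMAP, CH2Cl2) to (2S,3R)-3-(benzyloxy)-4-[methoxy(methyl)amino]-4-oxobutan-2-yl tetradecanoate F1, which Cp2Zr(H)Cl (THF, rt) reduces to (2S,3R)-3-(benzyloxy)-4-oxobutan-2-yl tetradecanoate F2 without touching the ester. Methylenation with Ph3P=CH2 (THF, −78 → 0 °C) gives (2S,3S)-3-(benzyloxy)pent-4-en-2-yl tetradecanoate F3. Aldehyde 5 is condensed with NH2OH·HCl/NaOAc to 2-(1,3-oxazol-5-ylmethyl)-1,3-oxazole-4-carbaldehyde oxime F4. PhI(OAc)2 (MeOH, cat. TFA) oxidises it in the presence of F3 to 2-(1,3-oxazol-5-ylmethyl)-1,3-oxazole-4-carbonitrile oxide F5. The cycloaddition forms the same C5–C6 bond and should give (2S,3R)-3-(benzyloxy)-3-[(5S)-3-{2-(1,3-oxazol-5-ylmethyl)-1,3-oxazol-4-yl}-4,5-dihydro-1,2-oxazol-5-yl]propan-2-yl tetradecanoate F6, with the new C4–O bond anti to the C3 benzyloxy group (inside-alkoxy effect). Mo(CO)6 in MeCN/H2O cleaves the N–O bond to (2S,3S,4S)-3-(benzyloxy)-4-hydroxy-6-[2-(1,3-oxazol-5-ylmethyl)-1,3-oxazol-4-yl]-6-oxohexan-2-yl tetradecanoate F7. Et2BOMe/NaBH4 (THF/MeOH, −78 °C, Narasaka–Prasad reduction) then reduces it 4,6-syn to 19.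

2. Step 1. The heteroaryl boronate may protodeboronate or lose its silyl group before transmetalation, and the chloride may hydrolyse under the basic aqueous conditions. Fallback (sets out from 1, returns at 4): the second oxazole ring is built on the side chain instead of being coupled. Stille coupling of 1 with tributyl(vinyl)stannane (Pd(PPh3)4, toluene, 90 °C) gives methyl 2-(prop-2-en-1-yl)-1,3-oxazole-4-carboxylate F8. Oxidative cleavage (OsO4 cat., NaIO4, 2,6-lutidine, dioxane/H2O) gives methyl 2-(2-oxoethyl)-1,3-oxazole-4-carboxylate F9. A van Leusen reaction with TosMIC (K2CO3, MeOH, reflux) converts the aldehyde carbon into C5 of the new oxazole and gives 4.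

3. Step 9. The oxazolyl carbinol C6–O bond may be hydrogenolysed, an oxazole ring may be partly reduced, or the oxazole nitrogens may poison the catalyst. Fallback (sets out from 19, returns at 20): non-reductive Lewis-acid debenzylation with BCl3 and pentamethylbenzene as cation scavenger (CH2Cl2, −78 °C, quench with MeOH/NaHCO3 at low temperature); no new compound is made (F0).

**Further compounds**

F1 | step 8 | (2S,3R)-3-(benzyloxy)-4-[methoxy(methyl)amino]-4-oxobutan-2-yl tetradecanoate | CCCCCCCCCCCCCC(=O)O[C@@H](C)[C@@H](OCc1ccccc1)C(=O)N(C)OC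
F2 | step 8 | (2S,3R)-3-(benzyloxy)-4-oxobutan-2-yl tetradecanoate | CCCCCCCCCCCCCC(=O)O[C@@H](C)[C@@H](OCc1ccccc1)C=O
F3 | step 8 | (2S,3S)-3-(benzyloxy)pent-4-en-2-yl tetradecanoate | CCCCCCCCCCCCCC(=O)O[C@@H](C)[C@@H](OCc1ccccc1)C=C
F4 | step 8 | (E)-2-(1,3-oxazol-5-ylmethyl)-1,3-oxazole-4-carbaldehyde oxime | O/N=C/c1coc(Cc2cnco2)n1
F5 | step 8 | 2-(1,3-oxazol-5-ylmethyl)-1,3-oxazole-4-carbonitrile oxide | [O-][N+]#Cc1coc(Cc2cnco2)n1
F6 | step 8 | (2S,3R)-3-(benzyloxy)-3-[(5S)-3-{2-(1,3-oxazol-5-ylmethyl)-1,3-oxazol-4-yl}-4,5-dihydro-1,2-oxazol-5-yl]propan-2-yl tetradecanoate | CCCCCCCCCCCCCC(=O)O[C@@H](C)[C@@H](OCc1ccccc1)[C@@H]1CC(=NO1)c1coc(Cc2cnco2)n1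
F7 | step 8 | (2S,3S,4S)-3-(benzyloxy)-4-hydroxy-6-[2-(1,3-oxazol-5-ylmethyl)-1,3-oxazol-4-yl]-6-oxohexan-2-yl tetradecanoate | CCCCCCCCCCCCCC(=O)O[C@@H](C)[C@@H](OCc1ccccc1)[C@@H](O)CC(=O)c1coc(Cc2cnco2)n1
F8 | step 1 | methyl 2-(prop-2-en-1-yl)-1,3-oxazole-4-carboxylate | C=CCc1nc(co1)C(=O)OC
F9 | step 1 | methyl 2-(2-oxoethyl)-1,3-oxazole-4-carboxylate | O=CCc1nc(co1)C(=O)OC
F0 | step 9 | none | none
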